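Assumption: the enol in the SMILES is the usual hydrogen-bonded keto–enol form of the 1,3-diketone; the ring is (1R,2R,6S) with C1 = acyl, C2 = 3,4-dimethoxyphenyl, C6 = 4-hydroxy-3-methoxyphenyl, so the acyl group is trans to both aryl groups.

## Retrosynthetic overview

1. Target 31 ⇐ bis-MOM ether 30 ⇐ C-acylation of the methyl-ketone enolate of cyclohexenyl ketone 25 with feruloyl donor 28 (late union of the two halves at the diketone CH2–CO bond).
2. 25 ⇐ acid 23 (MeLi, then C1 equilibrated to the all-equatorial isomer) ⇐ ring-closing metathesis of acyclic diene acid 22. The cyclohexene is the only ring made, and it is closed after all three stereocentres are in place.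
3. 22 ⇐ Ireland–Claisen rearrangement of ester 19 (C1–C2 bond; C2 by chirality transfer, C1 by enolate geometry) ⇐ acid 12 + allylic alcohol 18.
4. 12 ⇐ Rh/BINAP conjugate arylation of dienoate 10 with boronic acid 7 (sets C6); 18 ⇐ CBS reduction of enone 16.
5. Aryl units 4 and 14 ⇐ catechol; carbon chains ⇐ isopropyl acrylate, penta-1,4-diene, methyl vinyl ketone, acrylic acid.

## Route

Step 1
Reactants: 1 catechol
Product: 2 guaiacol (2-methoxyphenol)
Conditions: MeI (1.0 equiv), K2CO3 (1.0 equiv), acetone, reflux; NaOH extraction and distillation remove veratrole and catechol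
Reagents that add atoms: iodomethane, CI
Why: Williamson mono-O-methylation; with one equivalent of base and MeI the mono-ether dominates and is separable from the neutral diether and the water-soluble diol.

Step 2
Reactants: 2 guaiacol
Product: 3 4-bromo-2-methoxyphenol
Conditions: NBS (1.0 equiv), MeCN, 0 °C
Reagents that add atoms: N-bromosuccinimide, O=C1CCC(=O)N1Br
Why: Electrophilic aromatic bromination goes para to the free OH, the strongest director.

Step 3
Reactants: 3 4-bromo-2-methoxyphenol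
Product: 4 4-bromo-2-methoxy-1-(methoxymethoxy)benzene
Conditions: MOMCl, i-Pr2NEt, CH2Cl2, 0 °C → rt
Reagents that add atoms: chloromethyl methyl ether, COCCl
Why: O-alkylation of the phenol to a MOM acetal that tolerates organolithiums, Pd, Rh, Ru and bases and is removed by acid at the end.

Step 4
Reactants: 4 4-bromo-2-methoxy-1-(methoxymethoxy)benzene
Product: 7 [3-methoxy-4-(methoxymethoxy)phenyl]boronic acid, via aryllithium 5 (not isolated), via lithium aryltrimethoxyborate 6 (not isolated)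
Conditions: n-BuLi (1.05 equiv), THF, −78 °C; B(OMe)3 (1.5 equiv), −78 °C → rt; 1 M HCl to pH 5, 0 °C
Reagents that add atoms: trimethyl borate, COB(OC)OC; water, O
Why: Br–Li exchange at −78 °C is faster than MOM-directed ortho-lithiation, and borate trapping with mild hydrolysis gives the boronic acid.

Step 5
Reactants: 8 isopropyl acrylate; 9 penta-1,4-diene (4 equiv)
Product: 10 propan-2-yl (2E)-hexa-2,5-dienoate
Conditions: Hoveyda–Grubbs II (2 mol %), 1,4-benzoquinone (10 mol %), CH2Cl2, 40 °C, sealed tube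
Reagents that add atoms: none
Why: Olefin cross-metathesis of an acrylate with a terminal alkene is E-selective; excess diene suppresses double metathesis and benzoquinone suppresses Ru–H isomerisation of the skipped diene.

Step 6
Reactants: 7 [3-methoxy-4-(methoxymethoxy)phenyl]boronic acid (2 equiv); 10 propan-2-yl (2E)-hexa-2,5-dienoate
Product: 11 propan-2-yl (3S)-3-[3-methoxy-4-(methoxymethoxy)phenyl]hex-5-enoate
Conditions: Rh(acac)(C2H4)2 (3 mol %), (R)-BINAP (3.3 mol %), dioxane/H2O 10:1, 100 °C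
Reagents that add atoms: none
Why: Hayashi–Miyaura Rh(I)/BINAP asymmetric 1,4-addition to an (E)-enoate under base-free conditions, which the isolated terminal alkene and the skipped diene should survive; (R)-BINAP, the mirror image of the ligand that gives (S)-3-arylcyclohexanones, is expected to set C3 as (S), and the sense should be confirmed on the product.

Step 7
Reactants: 11 propan-2-yl (3S)-3-[3-methoxy-4-(methoxymethoxy)phenyl]hex-5-enoate
Product: 12 (3S)-3-[3-methoxy-4-(methoxymethoxy)phenyl]hex-5-enoic acid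
Conditions: LiOH·H2O (3 equiv), THF/MeOH/H2O, 40 °C; then 1 M HCl to pH 3–4, 0 °C
Reagents that add atoms: lithium hydroxide, [Li+].[OH-]
Why: Saponification; the β-stereocentre is not enolisable and the MOM ether survives cold pH 3–4.

Step 8
Reactants: 1 catechol
Product: 13 veratrole (1,2-dimethoxybenzene)
Conditions: MeI (2.5 equiv), K2CO3 (3 equiv), acetone, reflux
Reagents that add atoms: iodomethane, CI
Why: Exhaustive Williamson O-methylation.

Step 9
Reactants: 13 veratrole
Product: 14 4-bromo-1,2-dimethoxybenzene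
Conditions: NBS (1.05 equiv), MeCN, rt
Reagents that add atoms: N-bromosuccinimide, O=C1CCC(=O)N1Br
Why: Electrophilic bromination para to a methoxy group; the 4- and 5-positions are equivalent.

Step 10
Reactants: 14 4-bromo-1,2-dimethoxybenzene; 15 methyl vinyl ketone
Product: 16 (3E)-4-(3,4-dimethoxyphenyl)but-3-en-2-one
Conditions: Pd(OAc)2 (2 mol %), P(o-tol)3 (4 mol %), Et3N (2 equiv), DMF, 100 °C
Reagents that add atoms: none
Why: Mizoroki–Heck arylation of an electron-poor alkene gives the (E)-enone by syn-insertion and syn-β-hydride elimination.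

Step 11
Reactants: 16 (3E)-4-(3,4-dimethoxyphenyl)but-3-en-2-one
Product: 18 (2S,3E)-4-(3,4-dimethoxyphenyl)but-3-en-2-ol, via alkoxycatecholborane 17 (not isolated)
Conditions: (R)-2-methyl-CBS-oxazaborolidine (10 mol %), catecholborane (1.5 equiv), toluene, −78 °C; 1 M NaOH work-up
Reagents that add atoms: none
Why: Corey–Bakshi–Shibata 1,2-reduction in which the styryl group is the large substituent, so the (R)-catalyst gives the (S)-carbinol; catecholborane at −78 °C avoids hydroboration and 1,4-reduction.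

Step 12
Reactants: 12 (3S)-3-[3-methoxy-4-(methoxymethoxy)phenyl]hex-5-enoic acid; 18 (2S,3E)-4-(3,4-dimethoxyphenyl)but-3-en-2-ol
Product: 19 (2S,3E)-4-(3,4-dimethoxyphenyl)but-3-en-2-yl (3S)-3-[3-methoxy-4-(methoxymethoxy)phenyl]hex-5-enoate
Conditions: DCC (1.2 equiv), DMAP (0.1 equiv), CH2Cl2, 0 °C → rt; chromatography on Et3N-deactivated silica
Reagents that add atoms: none
Why: Steglich esterification under neutral conditions acylates the carbinol oxygen with retention and avoids ionising the electron-rich allylic alcohol.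

Step 13
Reactants: 19 (2S,3E)-4-(3,4-dimethoxyphenyl)but-3-en-2-yl (3S)-3-[3-methoxy-4-(methoxymethoxy)phenyl]hex-5-enoate
Product: 22 (2R,3R,4E)-3-(3,4-dimethoxyphenyl)-2-{(1S)-1-[3-methoxy-4-(methoxymethoxy)phenyl]but-3-en-1-yl}hex-4-enoic acid, via silyl ketene acetal 20 (not isolated), via trimethylsilyl ester 21 (not isolated)
Conditions: LDA (1.3 equiv) added to 19 and TMSCl/Et3N (1:1, 3 equiv), THF, −78 °C; then rt → 60 °C, 3 h; aqueous work-up at pH 4
Reagents that add atoms: none
Why: Ireland–Claisen [3,3] rearrangement through a chair with the carbinol methyl pseudo-equatorial transfers the (S)-C–O centre to the new (3R) benzylic centre and an (E)-propenyl group, while the (E)-silyl ketene acetal from LDA/THF gives (2R) as the major C2 epimer (the minor one converges in step 15).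

Step 14
Reactants: 22 (2R,3R,4E)-3-(3,4-dimethoxyphenyl)-2-{(1S)-1-[3-methoxy-4-(methoxymethoxy)phenyl]but-3-en-1-yl}hex-4-enoic acid
Product: 23 (1R,2R,6S)-2-(3,4-dimethoxyphenyl)-6-[3-methoxy-4-(methoxymethoxy)phenyl]cyclohex-3-ene-1-carboxylic acid
Conditions: Grubbs II (5 mol %), CH2Cl2 (5 mM), 40 °C
Reagents that add atoms: none
Why: Ring-closing metathesis of the allyl and propenyl arms closes the six-membered ring with loss of propene and places the alkene next to the dimethoxyphenyl-bearing carbon without touching a stereocentre.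

Step 15
Reactants: 23 (1R,2R,6S)-2-(3,4-dimethoxyphenyl)-6-[3-methoxy-4-(methoxymethoxy)phenyl]cyclohex-3-ene-1-carboxylic acid
Product: 25 1-{(1R,2R,6S)-2-(3,4-dimethoxyphenyl)-6-[3-methoxy-4-(methoxymethoxy)phenyl]cyclohex-3-en-1-yl}ethan-1-one, via dilithium gem-diolate 24 (not isolated)
Conditions: MeLi (3.5 equiv), THF, 0 °C → rt; inverse quench into cold 0.5 M HCl; crude ketone, NaOMe (0.3 equiv), MeOH/THF, rt, 12 h
Reagents that add atoms: methyllithium, [Li]C
Why: MeLi addition to the lithium carboxylate stops at the gem-diolate, which gives the methyl ketone on quench; NaOMe then equilibrates the only enolisable ring centre (C1) to the all-equatorial isomer with acetyl trans to both aryl groups, the (1R) configuration of the target.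

Step 16
Reactants: 4 4-bromo-2-methoxy-1-(methoxymethoxy)benzene; 26 acrylic acid
Product: 27 (2E)-3-[3-methoxy-4-(methoxymethoxy)phenyl]prop-2-enoic acid
Conditions: Pd(OAc)2 (2 mol %), P(o-tol)3 (4 mol %), Et3N (3 equiv), DMF, 100 °C; then cold 1 M HCl to pH 3
Reagents that add atoms: none
Why: Mizoroki–Heck arylation of acrylate gives the (E)-cinnamic acid directly.

Step 17
Reactants: 27 (2E)-3-[3-methoxy-4-(methoxymethoxy)phenyl]prop-2-enoic acid
Product: 28 1-{(2E)-3-[3-methoxy-4-(methoxymethoxy)phenyl]prop-2-enoyl}-1H-benzotriazole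
Conditions: 1H-benzotriazole (1.1 equiv), DCC (1.1 equiv), CH2Cl2, 0 °C → rt
Reagents that add atoms: 1H-benzotriazole, c1ccc2[nH]nnc2c1
Why: Carbodiimide coupling under neutral conditions gives an isolable N-acylbenzotriazole, a C-selective acyl donor, without exposing the MOM ether to acid.

Step 18
Reactants: 25 1-{(1R,2R,6S)-2-(3,4-dimethoxyphenyl)-6-[3-methoxy-4-(methoxymethoxy)phenyl]cyclohex-3-en-1-yl}ethan-1-one; 28 1-{(2E)-3-[3-methoxy-4-(methoxymethoxy)phenyl]prop-2-enoyl}-1H-benzotriazole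
Product: 30 (2Z,4E)-1-{(1R,2R,6S)-2-(3,4-dimethoxyphenyl)-6-[3-methoxy-4-(methoxymethoxy)phenyl]cyclohex-3-en-1-yl}-3-hydroxy-5-[3-methoxy-4-(methoxymethoxy)phenyl]penta-2,4-dien-1-one, via lithium enolate 29 (not isolated)
Conditions: LiHMDS (2.2 equiv), THF, −78 °C, 45 min; 28 (1.1 equiv), −78 → −20 °C; AcOH quench
Reagents that add atoms: none
Why: Crossed Claisen-type C-acylation in which the kinetic methyl-side enolate attacks the non-enolisable acylbenzotriazole at the carbonyl and the second equivalent of base takes up the acidic diketone; no stereocentre is touched because C1 is already in its thermodynamic configuration.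

Step 19
Reactants: 30 (2Z,4E)-1-{(1R,2R,6S)-2-(3,4-dimethoxyphenyl)-6-[3-methoxy-4-(methoxymethoxy)phenyl]cyclohex-3-en-1-yl}-3-hydroxy-5-[3-methoxy-4-(methoxymethoxy)phenyl]penta-2,4-dien-1-one
Product: 31 (2Z,4E)-1-[(1R,2R,6S)-2-(3,4-dimethoxyphenyl)-6-(4-hydroxy-3-methoxyphenyl)cyclohex-3-en-1-yl]-3-hydroxy-5-(4-hydroxy-3-methoxyphenyl)penta-2,4-dien-1-one
Conditions: HCl (1.25 M in MeOH), THF, 40 °C
Reagents that add atoms: none
Why: Acid-catalysed transacetalisation of both aryl MOM ethers to methanol; the enolised diketone, the aryl methyl ethers and the isolated ring alkene are stable to dilute methanolic HCl.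

## Compound list

1 | catechol (benzene-1,2-diol) | Oc1ccccc1O | starting material
2 | guaiacol (2-methoxyphenol) | COc1ccccc1O | intermediate
3 | 4-bromo-2-methoxyphenol | COc1cc(Br)ccc1O | intermediate
4 | 4-bromo-2-methoxy-1-(methoxymethoxy)benzene | COCOc1ccc(Br)cc1OC | intermediate
5 | [3-methoxy-4-(methoxymethoxy)phenyl]lithium (in situ) | [Li]c1ccc(OCOC)c(OC)c1 | intermediate
6 | lithium trimethoxy[3-methoxy-4-(methoxymethoxy)phenyl]borate (in situ) | [Li+].CO[B-](OC)(OC)c1ccc(OCOC)c(OC)c1 | intermediate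
7 | [3-methoxy-4-(methoxymethoxy)phenyl]boronic acid | OB(O)c1ccc(OCOC)c(OC)c1 | intermediate
8 | isopropyl acrylate (propan-2-yl prop-2-enoate) | C=CC(=O)OC(C)C | starting material
9 | penta-1,4-diene | C=CCC=C | starting material
10 | propan-2-yl (2E)-hexa-2,5-dienoate | C=CC/C=C/C(=O)OC(C)C | intermediate
11 | propan-2-yl (3S)-3-[3-methoxy-4-(methoxymethoxy)phenyl]hex-5-enoate | CC(C)OC(=O)C[C@@H](c1ccc(OCOC)c(OC)c1)CC=C | intermediate
12 | (3S)-3-[3-methoxy-4-(methoxymethoxy)phenyl]hex-5-enoic acid | OC(=O)C[C@@H](c1ccc(OCOC)c(OC)c1)CC=C | intermediate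
13 | veratrole (1,2-dimethoxybenzene) | COc1ccccc1OC | intermediate
14 | 4-bromo-1,2-dimethoxybenzene | COc1ccc(Br)cc1OC | intermediate
15 | methyl vinyl ketone (but-3-en-2-one) | CC(=O)C=C | starting material
16 | (3E)-4-(3,4-dimethoxyphenyl)but-3-en-2-one | COc1ccc(/C=C/C(C)=O)cc1OC | intermediate
17 | 2-{[(2S,3E)-4-(3,4-dimethoxyphenyl)but-3-en-2-yl]oxy}-1,3,2-benzodioxaborole (in situ) | C[C@H](OB1Oc2ccccc2O1)/C=C/c1ccc(OC)c(OC)c1 | intermediate
18 | (2S,3E)-4-(3,4-dimethoxyphenyl)but-3-en-2-ol | C[C@H](O)/C=C/c1ccc(OC)c(OC)c1 | intermediate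
19 | (2S,3E)-4-(3,4-dimethoxyphenyl)but-3-en-2-yl (3S)-3-[3-methoxy-4-(methoxymethoxy)phenyl]hex-5-enoate | C[C@H](OC(=O)C[C@@H](c1ccc(OCOC)c(OC)c1)CC=C)/C=C/c1ccc(OC)c(OC)c1 | intermediate
20 | (E)-O-trimethylsilyl ketene acetal of ester 19 (in situ) | C[C@H](O/C(O[Si](C)(C)C)=C\[C@@H](c1ccc(OCOC)c(OC)c1)CC=C)/C=C/c1ccc(OC)c(OC)c1 | intermediate
21 | trimethylsilyl ester of acid 22 (in situ) | C[Si](C)(C)OC(=O)[C@H]([C@@H](c1ccc(OCOC)c(OC)c1)CC=C)[C@@H](/C=C/C)c1ccc(OC)c(OC)c1 | intermediate
22 | (2R,3R,4E)-3-(3,4-dimethoxyphenyl)-2-{(1S)-1-[3-methoxy-4-(methoxymethoxy)phenyl]but-3-en-1-yl}hex-4-enoic acid | OC(=O)[C@H]([C@@H](c1ccc(OCOC)c(OC)c1)CC=C)[C@@H](/C=C/C)c1ccc(OC)c(OC)c1 | intermediate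
23 | (1R,2R,6S)-2-(3,4-dimethoxyphenyl)-6-[3-methoxy-4-(methoxymethoxy)phenyl]cyclohex-3-ene-1-carboxylic acid | OC(=O)[C@@H]1[C@@H](c2ccc(OCOC)c(OC)c2)CC=C[C@H]1c1ccc(OC)c(OC)c1 | intermediate
24 | dilithium gem-diolate from MeLi addition to the lithium salt of 23 (in situ) | CC(O[Li])(O[Li])[C@@H]1[C@@H](c2ccc(OCOC)c(OC)c2)CC=C[C@H]1c1ccc(OC)c(OC)c1 | intermediate
25 | 1-{(1R,2R,6S)-2-(3,4-dimethoxyphenyl)-6-[3-methoxy-4-(methoxymethoxy)phenyl]cyclohex-3-en-1-yl}ethan-1-one | CC(=O)[C@@H]1[C@@H](c2ccc(OCOC)c(OC)c2)CC=C[C@H]1c1ccc(OC)c(OC)c1 | intermediate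
26 | acrylic acid | C=CC(=O)O | starting material
27 | (2E)-3-[3-methoxy-4-(methoxymethoxy)phenyl]prop-2-enoic acid | COCOc1ccc(/C=C/C(=O)O)cc1OC | intermediate
28 | 1-{(2E)-3-[3-methoxy-4-(methoxymethoxy)phenyl]prop-2-enoyl}-1H-benzotriazole | COCOc1ccc(/C=C/C(=O)n2nnc3ccccc32)cc1OC | intermediate
29 | methyl-side lithium enolate of ketone 25 (in situ) | C=C(O[Li])[C@@H]1[C@@H](c2ccc(OCOC)c(OC)c2)CC=C[C@H]1c1ccc(OC)c(OC)c1 | intermediate
30 | (2Z,4E)-1-{(1R,2R,6S)-2-(3,4-dimethoxyphenyl)-6-[3-methoxy-4-(methoxymethoxy)phenyl]cyclohex-3-en-1-yl}-3-hydroxy-5-[3-methoxy-4-(methoxymethoxy)phenyl]penta-2,4-dien-1-one | COCOc1ccc(/C=C/C(O)=C/C(=O)[C@@H]2[C@@H](c3ccc(OCOC)c(OC)c3)CC=C[C@H]2c2ccc(OC)c(OC)c2)cc1OC | intermediate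
31 | (2Z,4E)-1-[(1R,2R,6S)-2-(3,4-dimethoxyphenyl)-6-(4-hydroxy-3-methoxyphenyl)cyclohex-3-en-1-yl]-3-hydroxy-5-(4-hydroxy-3-methoxyphenyl)penta-2,4-dien-1-one | COc1cc(/C=C/C(O)=C/C(=O)[C@@H]2[C@@H](c3ccc(O)c(OC)c3)CC=C[C@H]2c2ccc(OC)c(OC)c2)ccc1O | target

## Step count

Total step count: 19.
Longest linear sequence: 12 steps (steps 1, 2, 3, 4, 6, 7, 12, 13, 14, 15, 18, 19; compounds 1 → 2 → 3 → 4 → 7 → 11 → 12 → 19 → 22 → 23 → 25 → 30 → 31).

## Steps most likely to fail

**Step 6 (Rh arylation of the skipped dienoate).** The risks are isomerisation of 10 to the conjugated dienoate and an unverified facial sense on this substrate. The fallback sets out from 7 and comes back at 12. Boronic acid 7 is added under the same Rh(acac)(C2H4)2/(R)-BINAP conditions to purchased 5,6-dihydro-2H-pyran-2-one (O=C1C=CCCO1), a well-behaved cyclic acceptor, to give (4R)-4-[3-methoxy-4-(methoxymethoxy)phenyl]oxan-2-one F1. DIBAL-H (CH2Cl2, −78 °C) reduces it to the lactol (4R)-4-[3-methoxy-4-(methoxymethoxy)phenyl]oxan-2-ol F2. Wittig methylenation (Ph3PCH3Br, KOtBu, THF) opens the lactol to (3S)-3-[3-methoxy-4-(methoxymethoxy)phenyl]hex-5-en-1-ol F3. TEMPO/PhI(OAc)2 in MeCN/H2O oxidises the primary alcohol to acid 12. The former lactone carbonyl becomes the allyl arm, which is why the (R)-lactone gives the (S)-acid.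

**Step 13 (Ireland–Claisen rearrangement).** The electron-rich secondary cinnamyl-type ester 19 may ionise, which would erode chirality transfer.

**Step 18 (C-acylation with the cinnamoyl donor).** O-acylation, Michael addition to 28 or incomplete conversion of the valuable ketone are possible. The fallback sets out from 25 and 4 and comes back at 31; it builds the enone by a boron-templated aldol condensation instead.
- Ketone 25 is C-acetylated (LiHMDS, THF, −78 °C; 1-acetylbenzotriazole) to 1-{(1R,2R,6S)-2-(3,4-dimethoxyphenyl)-6-[3-methoxy-4-(methoxymethoxy)phenyl]cyclohex-3-en-1-yl}butane-1,3-dione F4.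
- Bromide 4 is lithiated to 5 and formylated with DMF to 3-methoxy-4-(methoxymethoxy)benzaldehyde F5.
- F4 is heated with B2O3 and tributyl borate in EtOAc, so that the boron chelate masks the central CH2. F5 and n-BuNH2 are then added at 70 °C, and condensation occurs only at the terminal methyl group.
- Warm 1 M HCl in MeOH breaks the boron chelate and removes both MOM groups, giving 31 directly.

## Further compounds

F1 | step 6 | (4R)-4-[3-methoxy-4-(methoxymethoxy)phenyl]oxan-2-one | O=C1C[C@H](c2ccc(OCOC)c(OC)c2)CCO1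
F2 | step 6 | (4R)-4-[3-methoxy-4-(methoxymethoxy)phenyl]oxan-2-ol (anomer mixture) | OC1C[C@H](c2ccc(OCOC)c(OC)c2)CCO1
F3 | step 6 | (3S)-3-[3-methoxy-4-(methoxymethoxy)phenyl]hex-5-en-1-ol | OCC[C@@H](c1ccc(OCOC)c(OC)c1)CC=C
F4 | step 18 | 1-{(1R,2R,6S)-2-(3,4-dimethoxyphenyl)-6-[3-methoxy-4-(methoxymethoxy)phenyl]cyclohex-3-en-1-yl}butane-1,3-dione | CC(=O)CC(=O)[C@@H]1[C@@H](c2ccc(OCOC)c(OC)c2)CC=C[C@H]1c1ccc(OC)c(OC)c1
F5 | step 18 | 3-methoxy-4-(methoxymethoxy)benzaldehyde | COCOc1ccc(C=O)cc1OC
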